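Only one carbon of the target is stereogenic: C10' of the undecyl chain on C6 of the 2-methoxy-3,5-dimethyl-4-pyranone ring, the carbon that also holds the terminal methyl C11'. Everything rests on making the C10'–C11' bond last in the skeleton: a chiral titanium bis(sulfonamide) catalyst passes a methyl group from dimethylzinc to one face of an achiral C10' aldehyde, so bond and S carbinol arise in one operation while the electron-rich ring C4 carbonyl stays untouched. The precursor is a decanal carrying the finished methoxypyranone at its far end, built from undec-10-enoic acid and methyl 2-methyl-3-oxopentanoate by dianion acylation, cyclisation, O-methylation, hydroboration–oxidation and alcohol oxidation. Acetylation completes the target.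

Key step: step 6

Assumption: the (1R,2R) enantiomer of the bis(trifluoromethanesulfonamide) ligand is taken to direct the methyl group to the Si face of the aldehyde, as is usual for alkyl transfer with this ligand class, which corresponds to S at C10'; were the sense opposite, the equally available (1S,2S) ligand would be used with no other change.

Step 1
Reactants: 1 undec-10-enoic acid; 2 methyl 2-methyl-3-oxopentanoate
Product: 5 methyl 2,4-dimethyl-3,5-dioxopentadec-14-enoate, via undec-10-enoyl imidazolide 3 (not isolated), via dilithiated keto ester dianion 4 (not isolated)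
Conditions: 1, CDI, THF, rt; solution added to 4 [2 (about 3.3 equiv), LiN(iPr)2 (about 6.6 equiv), THF, −78 → 0 °C] at −78 °C, then → −30 °C; aq. HCl
Reagents that add atoms: none
Why: Acylation of a β-keto ester dianion (Claisen-type condensation), in which the terminal carbanion of 4 is the more nucleophilic site and attacks acyl imidazolide 3 at carbon, while the surplus dianion absorbs the imidazole N–H and the acidic tricarbonyl product.

Step 2
Reactants: 5 methyl 2,4-dimethyl-3,5-dioxopentadec-14-enoate
Product: 6 6-(dec-9-en-1-yl)-4-hydroxy-3,5-dimethyl-2H-pyran-2-one
Conditions: DBU, toluene, 60 °C; aq. HCl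
Reagents that add atoms: none
Why: Base-mediated lactonisation (intramolecular transesterification), in which the enolate oxygen of the C5 ketone attacks the methyl ester in a 6-exo-trig acyl substitution and expels methoxide to give the stabilised 4-hydroxy-2-pyranone.

Step 3
Reactants: 6 6-(dec-9-en-1-yl)-4-hydroxy-3,5-dimethyl-2H-pyran-2-one
Product: 8 2-(dec-9-en-1-yl)-6-methoxy-3,5-dimethyl-4H-pyran-4-one, via 4-hydroxy-2-methoxypyrylium triflate 7 (not isolated)
Conditions: CF3SO3CH3, CH2Cl2, rt; aq. NaHCO3
Reagents that add atoms: methyl trifluoromethanesulfonate, COS(=O)(=O)C(F)(F)F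
Why: Regioselective O-alkylation with a hard methylating agent, since without base the lactone carbonyl oxygen of 6 is the most nucleophilic site and its methylation gives the aromatic pyrylium salt 7, which resists a second methylation and loses the O–H proton on bicarbonate work-up to leave the 4-pyranone.

Step 4
Reactants: 8 2-(dec-9-en-1-yl)-6-methoxy-3,5-dimethyl-4H-pyran-4-one
Product: 10 2-(10-hydroxydecyl)-6-methoxy-3,5-dimethyl-4H-pyran-4-one, via trialkylborane 9 (not isolated)
Conditions: 9-BBN, THF, 0 °C → rt; NaBO3·4H2O, H2O, rt
Reagents that add atoms: sodium perborate tetrahydrate (hydrate water omitted), [Na+].[Na+].O[B-]1(O)OO[B-](O)(O)OO1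
Why: Anti-Markovnikov hydroboration–oxidation, in which the bulky dialkylborane adds boron to the terminal carbon of the monosubstituted alkene much faster than it touches the vinylogous ester carbonyl, and perborate oxidises the C–B bond under nearly neutral conditions that spare the methoxypyranone.

Step 5
Reactants: 10 2-(10-hydroxydecyl)-6-methoxy-3,5-dimethyl-4H-pyran-4-one
Product: 11 10-(6-methoxy-3,5-dimethyl-4-oxo-4H-pyran-2-yl)decanal
Conditions: Dess–Martin periodinane, NaHCO3, CH2Cl2, 0 °C → rt
Reagents that add atoms: none
Why: Dess–Martin oxidation, in which ligand exchange at pentavalent iodine and intramolecular removal of the carbinol hydrogen convert the primary alcohol into the aldehyde without over-oxidation, the bicarbonate buffer keeping acetic acid away from the methoxypyranone.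

Step 6
Reactants: 11 10-(6-methoxy-3,5-dimethyl-4-oxo-4H-pyran-2-yl)decanal; 12 dimethylzinc
Product: 13 (S)-2-(10-hydroxyundecyl)-6-methoxy-3,5-dimethyl-4H-pyran-4-one
Conditions: Zn(CH3)2 (3 equiv, toluene solution), Ti(OiPr)4 (1.5 equiv), (1R,2R)-N,N'-(cyclohexane-1,2-diyl)bis(1,1,1-trifluoromethanesulfonamide) (10 mol %), toluene, −20 → 0 °C; sat. aq. NH4Cl
Reagents that add atoms: dimethylzinc (compound 12), C[Zn]C
Why: The bis(sulfonamide) replaces two isopropoxides on titanium to give a chiral, strongly Lewis-acidic complex, zinc passes a methyl group to titanium, the aldehyde oxygen of 11 binds to the chiral centre and the methyl migrates to the carbonyl carbon, forming C10'–C11'; aqueous work-up releases the alcohol. The closest known reaction type is the titanium-promoted, bis(sulfonamide)-catalysed enantioselective addition of dialkylzincs to unbranched aliphatic aldehydes, of which methyl transfer is the slowest member, hence the excess of 12 and the warmer end temperature. No ring is closed in this step. The new stereocentre C10' is controlled by the ligand alone: its (1R,2R) backbone should leave the Si face of the bound aldehyde open to the methyl group, which gives S because the substrate has no stereocentre or branch near C10' that could oppose the catalyst. The step needs chemoselectivity for the aldehyde over the ring C4 carbonyl, and the substrate secures it because that carbonyl is a doubly vinylogous carbonate flanked by the C3 and C5 methyl groups and is far less electrophilic, while the non-basic methyl donor neither adds in conjugate fashion nor deprotonates the ring methyls or C1'.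

Step 7
Reactants: 13 (S)-2-(10-hydroxyundecyl)-6-methoxy-3,5-dimethyl-4H-pyran-4-one
Product: 14 (S)-11-(6-methoxy-3,5-dimethyl-4-oxo-4H-pyran-2-yl)undecan-2-yl acetate
Conditions: Ac2O, pyridine, DMAP (cat.), CH2Cl2, 0 °C → rt
Reagents that add atoms: acetic anhydride, CC(=O)OC(C)=O
Why: DMAP-catalysed acylation through an N-acetylpyridinium ion, in which the alcohol oxygen attacks the acyl carbon so that the C10'–O bond is never broken and the S configuration is retained.

Compound list
1 | undec-10-enoic acid | OC(=O)CCCCCCCCC=C | starting material
2 | methyl 2-methyl-3-oxopentanoate (racemic, enolisable) | CCC(=O)C(C)C(=O)OC | starting material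
3 | 1-(1H-imidazol-1-yl)undec-10-en-1-one (undec-10-enoyl imidazolide) | C=CCCCCCCCCC(=O)n1ccnc1 | intermediate (not isolated)
4 | dilithium dianion of methyl 2-methyl-3-oxopentanoate (metalated at C2 and C4) | [Li+].[Li+].C[CH-]C(=O)[C-](C)C(=O)OC | intermediate (not isolated)
5 | methyl 2,4-dimethyl-3,5-dioxopentadec-14-enoate (mixture of diastereomers and enol forms; no stereocentre is carried on) | C=CCCCCCCCCC(=O)C(C)C(=O)C(C)C(=O)OC | intermediate
6 | 6-(dec-9-en-1-yl)-4-hydroxy-3,5-dimethyl-2H-pyran-2-one | C=CCCCCCCCCc1oc(=O)c(C)c(O)c1C | intermediate
7 | 2-(dec-9-en-1-yl)-4-hydroxy-6-methoxy-3,5-dimethylpyrylium trifluoromethanesulfonate | COc1[o+]c(CCCCCCCCC=C)c(C)c(O)c1C.[O-]S(=O)(=O)C(F)(F)F | intermediate (not isolated)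
8 | 2-(dec-9-en-1-yl)-6-methoxy-3,5-dimethyl-4H-pyran-4-one | COc1oc(CCCCCCCCC=C)c(C)c(=O)c1C | intermediate
9 | 2-[10-(9-borabicyclo[3.3.1]nonan-9-yl)decyl]-6-methoxy-3,5-dimethyl-4H-pyran-4-one | COc1oc(CCCCCCCCCCB2C3CCCC2CCC3)c(C)c(=O)c1C | intermediate (not isolated)
10 | 2-(10-hydroxydecyl)-6-methoxy-3,5-dimethyl-4H-pyran-4-one | COc1oc(CCCCCCCCCCO)c(C)c(=O)c1C | intermediate
11 | 10-(6-methoxy-3,5-dimethyl-4-oxo-4H-pyran-2-yl)decanal | COc1oc(CCCCCCCCCC=O)c(C)c(=O)c1C | intermediate
12 | dimethylzinc | C[Zn]C | starting material
13 | (S)-2-(10-hydroxyundecyl)-6-methoxy-3,5-dimethyl-4H-pyran-4-one | COc1oc(CCCCCCCCC[C@H](C)O)c(C)c(=O)c1C | intermediate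
14 | (S)-11-(6-methoxy-3,5-dimethyl-4-oxo-4H-pyran-2-yl)undecan-2-yl acetate | COc1oc(CCCCCCCCC[C@H](C)OC(C)=O)c(C)c(=O)c1C | target

Total step count: 7. Longest linear sequence: 7 steps (1 → 14).

Steps most likely to fail

Step 6. Methyl transfer from zinc is slow, so uncatalysed background addition or isopropoxide-mediated reduction of the aldehyde may compete. The Lewis-basic pyranone oxygen may also tie up titanium. The outcome would be poor facial selectivity or low conversion. In the fallback the stereocentre is set by enzymatic resolution instead of by catalyst control. Aldehyde 11 is treated with the achiral, aldehyde-selective CH3Ti(OiPr)3 (from CH3Li and ClTi(OiPr)3, THF, −40 → 0 °C) to give racemic 2-(10-hydroxyundecyl)-6-methoxy-3,5-dimethyl-4H-pyran-4-one F1. Candida antarctica lipase B with vinyl acetate in hexane/MTBE at rt should then acetylate the R enantiomer, following the usual preference of this lipase for methyl carbinols. This gives (R)-11-(6-methoxy-3,5-dimethyl-4-oxo-4H-pyran-2-yl)undecan-2-yl acetate F2 and leaves the S alcohol, which is separated by chromatography. The fallback sets out from 11 and returns to the route at 13, at the cost of at most half of the material.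

Step 3. Methylation may occur at the C4 oxygen instead of the lactone carbonyl oxygen, or at both oxygens, which would erode the regiochemical outcome. In the fallback the methoxy group is kept from the ester instead of being installed. Diketo ester 5 is cyclodehydrated with PPh3 and CCl4 in THF at rt. The enol of the C5 ketone is activated as an oxyphosphonium or vinyl chloride and displaced by the ester carbonyl oxygen in an addition–elimination. The ring oxygen then comes from the ester carbonyl and OCH3 stays on ring C2. The fallback sets out from 5 and returns at 8, bypassing 6 and 7, and makes no compound outside the list (F0).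

Step 1. Proton transfer from the α-methylene of the acyl imidazolide or from imidazole may quench the dianion, and O-acylation may compete, so C-acylation could stall. In the fallback the same carbon–carbon bond is made by aldol addition followed by oxidation. Dianion 4, made from 2 as before, is added to commercial undec-10-enal (THF, −78 °C) to give methyl 5-hydroxy-2,4-dimethyl-3-oxopentadec-14-enoate F3 as a diastereomer mixture. Dess–Martin oxidation (CH2Cl2, NaHCO3, rt) converts it into the diketo ester. The fallback sets out from 2 and returns at 5.

Further compounds
F1 | step 6 | racemic 2-(10-hydroxyundecyl)-6-methoxy-3,5-dimethyl-4H-pyran-4-one | COc1oc(CCCCCCCCCC(C)O)c(C)c(=O)c1C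
F2 | step 6 | (R)-11-(6-methoxy-3,5-dimethyl-4-oxo-4H-pyran-2-yl)undecan-2-yl acetate | COc1oc(CCCCCCCCC[C@@H](C)OC(C)=O)c(C)c(=O)c1C
F0 | step 3 | none | none
F3 | step 1 | methyl 5-hydroxy-2,4-dimethyl-3-oxopentadec-14-enoate (diastereomer mixture, configuration undefined) | C=CCCCCCCCCC(O)C(C)C(=O)C(C)C(=O)OC
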